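**Retrosynthetic overview** (briarane numbering: ten-membered ring C1–C10; cyclohexenone C1, C10, C11, C12, C13, C14; lactone O–C7, C8, C17, C19; one-carbon branches C15, C16, C18, C20)
1. Last steps: C16 PMB ether off, C9/C11 acetates on. Before that the cyclohexenone is cut at C12–C13 and C13=C14 into a C14 aldehyde, a C12 methyl ester and a one-carbon silyl ynolate: a (5+1) annulation by [2+2] cycloaddition, Dieckmann closure and loss of CO2.
2. γ-Lactone: SmI2 Reformatsky reaction of a C7 2-bromopropanoate onto a C8 ketone; C7–O from Sharpless epoxidation and Ti-mediated epoxide opening; ten-membered ring: Nozaki–Hiyama–Kishi closure of C8–C9.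
3. C1–C10 bond, quaternary C1 and (E)-C2=C3: dianionic Ireland–Claisen rearrangement of the ester of (S)-citramalic acid 1-methyl ester (C9–C12, C20) with an (S)-allylic alcohol (C1–C8, C14–C16) made by Keck allylation, RCM and Takai olefination.
4. Ring order: dihydropyranone (temporary, opened) → ten-membered carbocycle → 7,8-epoxide (temporary, opened) → γ-lactone → 2,3-epoxide → cyclohexenone (last).
5. Enabling feature: in the six-membered ring C13 is the only unsubstituted carbon and lies between C14 (on the quaternary C1) and the C12 carbonyl (on the fully substituted C11); the 1,5-related aldehyde and ester of the seco compound cannot enolise, so one carbon can be stitched between them.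

Key step: step 22

Remarks: (i) 2-Bromopropanoic acid is used as the racemate, because its stereocentre becomes an enolate in step 19. (ii) Lactol 12 is an anomeric mixture; C13/C14 of 32 and 33 are transient and left undefined. (iii) For the large intermediates the SMILES defines the configuration; every centre already present has the spatial arrangement it has in 37 (CIP letters can change with the substituents).

**Step 1**
Reactants: 1 1,1-dimethoxypropan-2-one; 2 diethyl [2-(methoxy(methyl)amino)-2-oxoethyl]phosphonate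
Product: 3 (E)-N,4,4-trimethoxy-N,3-dimethylbut-2-enamide
Conditions: NaH, THF, 0 °C → rt
Reagents that add atoms: none
Why: Horner–Wadsworth–Emmons olefination of the ketone; the bulky dimethoxymethyl group should end up trans to the amide (E).

**Step 2**
Reactants: 3 (E)-N,4,4-trimethoxy-N,3-dimethylbut-2-enamide
Product: 4 (E)-4,4-dimethoxy-3-methylbut-2-enal
Conditions: DIBAL-H (1.2 equiv), THF, −78 °C; Rochelle salt
Reagents that add atoms: none
Why: Weinreb amide reduction stops at the aldehyde through the chelated aluminium hemiaminal.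

**Step 3**
Reactants: 5 2-methylenepropane-1,3-diol
Product: 6 2-{[(4-methoxybenzyl)oxy]methyl}prop-2-en-1-ol
Conditions: NaH (1 equiv), PMBCl, Bu4NI (cat.), THF–DMF, 0 °C → rt (diol in excess)
Reagents that add atoms: 4-methoxybenzyl chloride, COc1ccc(CCl)cc1
Why: Williamson mono-etherification of the symmetric diol.

**Step 4**
Reactants: 6 2-{[(4-methoxybenzyl)oxy]methyl}prop-2-en-1-ol
Product: 8 tributyl(2-{[(4-methoxybenzyl)oxy]methyl}allyl)stannane, via allylic mesylate 7 (not isolated)
Conditions: MsCl, Et3N, THF, −20 °C; then Bu3SnLi (from Bu3SnH, LDA), −78 → 0 °C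
Reagents that add atoms: tributylstannyllithium, [Li][Sn](CCCC)(CCCC)CCCC
Why: mesylation followed by SN2 displacement with the stannyl anion.

**Step 5**
Reactants: 4 (E)-4,4-dimethoxy-3-methylbut-2-enal; 8 tributyl(2-{[(4-methoxybenzyl)oxy]methyl}allyl)stannane
Product: 9 (2E,4S)-1,1-dimethoxy-6-{[(4-methoxybenzyl)oxy]methyl}-2-methylhepta-2,6-dien-4-ol
Conditions: (S)-BINOL (20 mol %), Ti(OiPr)4 (10 mol %), 4 Å MS, CH2Cl2, −20 °C
Reagents that add atoms: none
Why: Keck asymmetric allylation (1,2-addition to the enal); the (S)-BINOL–Ti catalyst sets the C3 carbinol as S.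

**Step 6**
Reactants: 9 (2E,4S)-dienol
Product: 10 (2E,4S)-1,1-dimethoxy-6-{[(4-methoxybenzyl)oxy]methyl}-2-methylhepta-2,6-dien-4-yl prop-2-enoate
Conditions: acryloyl chloride, Et3N, DMAP (cat.), CH2Cl2, 0 °C
Reagents that add atoms: acryloyl chloride, C=CC(=O)Cl
Why: O-acylation of the secondary alcohol.

**Step 7**
Reactants: 10 acrylate
Product: 11 (6S)-6-[(1E)-3,3-dimethoxy-2-methylprop-1-enyl]-4-{[(4-methoxybenzyl)oxy]methyl}-5,6-dihydro-2H-pyran-2-one
Conditions: Grubbs second-generation catalyst (5 mol %), CH2Cl2, 40 °C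
Reagents that add atoms: none
Why: ring-closing metathesis of the acrylate with the 1,1-disubstituted alkene; the six-membered ring fixes the C5=C6 geometry (C4 and C7 cis), and the trisubstituted acetal alkene does not take part.

**Step 8**
Reactants: 11 dihydropyranone
Product: 12 (6S)-6-[(1E)-3,3-dimethoxy-2-methylprop-1-enyl]-4-{[(4-methoxybenzyl)oxy]methyl}-5,6-dihydro-2H-pyran-2-ol (anomers)
Conditions: DIBAL-H (1.1 equiv), CH2Cl2, −78 °C; Rochelle salt
Reagents that add atoms: none
Why: 1,2-reduction of the unsaturated lactone to the lactol at low temperature.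

**Step 9**
Reactants: 12 lactol
Product: 13 (2E,4S,6E,8E)-9-iodo-1,1-dimethoxy-6-{[(4-methoxybenzyl)oxy]methyl}-2-methylnona-2,6,8-trien-4-ol (C4 and C7 of the later ring cis across C5=C6)
Conditions: CrCl2 (6 equiv), CHI3 (2 equiv), THF–dioxane, 0 °C → rt
Reagents that add atoms: iodoform, IC(I)I
Why: Takai iodo-olefination of the open hydroxy-enal form of the lactol, E-selective at the new C7=C8 bond; the C3 hydroxyl is set free for the esterification.

**Step 10**
Reactants: 14 (S)-citramalic acid
Product: 16 (3S)-3-hydroxy-4-methoxy-3-methyl-4-oxobutanoic acid, via O-trifluoroacetyl citramalic anhydride 15 (not isolated)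
Conditions: (CF3CO)2O, 0 °C → rt; evaporate; MeOH, rt
Reagents that add atoms: methanol, CO
Why: the cyclic anhydride is opened by methanol at the carbonyl next to the oxygen-bearing carbon (as for malic acid) and the trifluoroacetate is lost by methanolysis, which differentiates the two carboxyls.

**Step 11**
Reactants: 13 dienyl iodide alcohol; 16 citramalic acid 1-methyl ester
Product: 17 allylic ester (C3–O–C9 ester of 13 with 16)
Conditions: EDC·HCl, DMAP, CH2Cl2, 0 °C → rt
Reagents that add atoms: none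
Why: Steglich-type esterification of the secondary allylic alcohol; the tertiary hydroxyl of 16 does not compete.

**Step 12**
Reactants: 17 allylic ester
Product: 19 Claisen acid (C9 carboxylic acid with the C1–C10 bond), via bis-silyl ketene acetal 18 (not isolated)
Conditions: LDA (2.3 equiv), THF, −78 °C; Me3SiCl/Et3N, −78 → 50 °C; 1 M HCl
Reagents that add atoms: none
Why: dianionic Ireland–Claisen rearrangement: the lithium chelate between the C11 alkoxide and the enolate oxygen fixes the enolate geometry (C11 cis to O-metal), and a chair transition state with the C4 chain equatorial at C3 transfers the C3 chirality to the quaternary C1 and to C10 and gives the (E)-C2=C3 alkene.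

**Step 13**
Reactants: 19 Claisen acid
Product: 21 C9 primary alcohol, via isobutyl carbonic anhydride 20 (not isolated)
Conditions: iBuOCOCl, N-methylmorpholine, THF, −15 °C; NaBH4, MeOH, −15 → 0 °C
Reagents that add atoms: none
Why: mixed-anhydride reduction with borohydride is selective for the activated carboxyl; the hindered methyl ester, the vinyl iodide and the acetal should survive.

**Step 14**
Reactants: 21 C9 primary alcohol
Product: 22 C9 aldehyde
Conditions: Dess–Martin periodinane, NaHCO3, CH2Cl2, 0 °C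
Reagents that add atoms: none
Why: buffered Dess–Martin oxidation of the primary alcohol; neutral conditions avoid retro-aldol cleavage and epimerisation at C10, and the tertiary hydroxyl is inert.

**Step 15**
Reactants: 22 C9 aldehyde
Product: 23 ten-membered (2E,5E,7E)-trien-9-ol (C9 carbinol as in 37)
Conditions: CrCl2 (10 equiv), NiCl2 (1 mol %), DMSO–THF, 2 mM, rt
Reagents that add atoms: none
Why: Nozaki–Hiyama–Kishi macrocyclisation: the alkenylchromium adds with retention of the (E)-C7=C8 geometry, and Cr(III) bridging the aldehyde oxygen and the free C11 hydroxyl should direct attack anti to the C1 substituent on C10, which sets C9.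

**Step 16**
Reactants: 23 trienol
Product: 24 7,8-epoxy-9-ol (trans-epoxide, erythro to the C9 hydroxyl)
Conditions: Ti(OiPr)4, D-(−)-diethyl tartrate, tBuOOH, 4 Å MS, CH2Cl2, −20 °C
Reagents that add atoms: tert-butyl hydroperoxide, CC(C)(C)OO
Why: Sharpless asymmetric epoxidation of the secondary allylic alcohol; D-(−)-tartrate is the matched partner for this carbinol, gives the erythro epoxy alcohol, and only the allylic C7=C8 bond reacts.

**Step 17**
Reactants: 24 epoxy alcohol; 25 2-bromopropanoic acid (racemic)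
Product: 26 7-O-(2-bromopropanoyl)-8,9-diol
Conditions: Ti(OiPr)4 (1.5 equiv), CH2Cl2, rt
Reagents that add atoms: none
Why: titanium-mediated opening of a 2,3-epoxy alcohol at the distal carbon by a carboxylic acid; C7 is also allylic, and the attack inverts C7 to the configuration of 37.

**Step 18**
Reactants: 26 bromopropanoate diol
Product: 27 8-ketone (9-hydroxy, 7-O-(2-bromopropanoyl))
Conditions: Dess–Martin periodinane (1.1 equiv), NaHCO3, CH2Cl2, 0 °C
Reagents that add atoms: none
Why: mono-oxidation of the less hindered C8 hydroxyl; the C9 hydroxyl is shielded by C10 with its two fully substituted neighbours.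

**Step 19**
Reactants: 27 keto bromopropanoate
Product: 28 γ-lactone triol (C8–C17 bond, C8 tertiary hydroxyl)
Conditions: SmI2 (2.5 equiv), THF, −78 °C; sat. NH4Cl
Reagents that add atoms: none
Why: intramolecular samarium Reformatsky reaction: the Sm(III) enolate, held by the O7 tether and chelated to the ketone and the free C9 hydroxyl, should add to C8 from the face anti to C10, and the C17 methyl takes the position anti to C9, which is also the thermodynamically favoured (epimerisable) arrangement.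

**Step 20**
Reactants: 28 lactone triol
Product: 29 2,3-epoxide (trans, configuration of 37)
Conditions: D-fructose-derived Shi ketone (0.3 equiv), Oxone, K2CO3, Bu4NHSO4, MeCN–DMM–aq. borate buffer, 0 °C
Reagents that add atoms: potassium peroxymonosulfate (Oxone), [K+].[O-]S(=O)(=O)OO
Why: Shi epoxidation of the trans-disubstituted C2=C3 bond with catalyst control of the face (R,R sense); the C5=C6 bond is deactivated by its two allylic C–O bonds.

**Step 21**
Reactants: 29 epoxide
Product: 31 C14 aldehyde 8,9,11-tris(triethylsilyl) ether, via lutidinium N,O-acetal triflate 30 (not isolated)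
Conditions: Et3SiOTf (6 equiv), 2,6-lutidine (9 equiv), CH2Cl2, −40 → 0 °C; then H2O
Reagents that add atoms: triethylsilyl trifluoromethanesulfonate, CC[Si](CC)(CC)OS(=O)(=O)C(F)(F)F
Why: silyl triflate/2,6-lutidine cleavage of the dimethyl acetal through the pyridinium salt, hydrolysed by water to the aldehyde, with silylation of the three hydroxyls in the same operation.

**Step 22**
Reactants: 31 aldehyde tris(triethylsilyl) ether
Product: 34 cyclohexenone 8,9,11-tris(triethylsilyl) ether, via lithium β-lactone enolate 32 (not isolated), via fused keto-β-lactone 33 (not isolated)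
Conditions: Me3SiC≡COLi (from Me3SiCHN2, n-BuLi, CO 1 atm, THF, −78 °C), THF, −78 → −20 °C; AcOH, −78 °C; then SiO2, PhMe, 80 °C
Reagents that add atoms: lithium (trimethylsilyl)ethynolate, [Li]OC#C[Si](C)(C)C, made in the flask from (trimethylsilyl)diazomethane, C[Si](C)(C)C=[N+]=[N-], n-butyllithium, [Li]CCCC, and carbon monoxide, [C-]#[O+]
Why: Proposed new method: the silyl ynolate adds to the only aldehyde by a stepwise [2+2] cycloaddition to give the β-lactone enolate 32, whose carbanion (the future C13) attacks the C12 methyl ester in a 6-(enolexo)-exo-trig Dieckmann closure; the expelled methoxide removes the C-silyl group as Me3SiOMe to leave a stabilised enolate, protonation gives 33, and thermal [2+2] cycloreversion extrudes CO2 to deliver the C13=C14 enone. The closest known reaction type is the tandem ynolate [2+2] cycloaddition/Dieckmann condensation/decarboxylation of δ-oxo esters to cyclohex-2-enones with alkyl ynolates; new here are the aldehyde acceptor, the α-quaternary ester and the silyl ynolate as an equivalent of the parent H-ynolate. The six-membered carbocycle is closed by the Dieckmann step, and the four-membered lactone formed by the cycloaddition is destroyed again. No stereocentre is created that survives: C13 and C14 of 33 become sp2, the ring enforces the cis C13=C14 geometry, and C1, C10 and C11 are already fixed. The step needs chemoselectivity: ynolates do not attack esters or lactones at −78 °C, the aldehyde on the quaternary C1 and the ester on the fully substituted C11 cannot enolise, the lactone carbonyl is out of reach of the enolate, the β-lactone enolate cannot β-eliminate because its C–O bond lies in the nodal plane of the enolate, and all hydroxyls are silylated.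

**Step 23**
Reactants: 34 enone tris(triethylsilyl) ether
Product: 35 enone 8,9,11-triol (C16 PMB ether)
Conditions: TBAF–AcOH (1:1), THF, 0 °C → rt
Reagents that add atoms: none
Why: buffered fluoride cleavage of the silyl ethers; acetic acid suppresses α-ketol rearrangement and retro-aldol pathways.

**Step 24**
Reactants: 35 enone triol
Product: 36 9,11-diacetate (8-OH free, C16 PMB ether)
Conditions: Ac2O, DMAP, Et3N, CH2Cl2, rt → 35 °C
Reagents that add atoms: acetic anhydride, CC(=O)OC(C)=O
Why: DMAP-catalysed acetylation of the secondary C9 hydroxyl and the tertiary α-ketol C11 hydroxyl; the tertiary C8 hydroxyl, flanked by C7, C9 and C17, should stay free.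

**Step 25**
Reactants: 36 diacetate PMB ether
Product: 37 CNP0155754.2
Conditions: DDQ, CH2Cl2–pH 7 buffer, 0 °C
Reagents that add atoms: none
Why: oxidative cleavage of the p-methoxybenzyl ether under neutral conditions that should spare the acetates, epoxide, enone and lactone.

**Compound list**
1 | 1,1-dimethoxypropan-2-one | CC(=O)C(OC)OC | starting material
2 | diethyl [2-(methoxy(methyl)amino)-2-oxoethyl]phosphonate | CCOP(=O)(OCC)CC(=O)N(C)OC | starting material
3 | (E)-N,4,4-trimethoxy-N,3-dimethylbut-2-enamide | CON(C)C(=O)/C=C(\C)C(OC)OC | intermediate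
4 | (E)-4,4-dimethoxy-3-methylbut-2-enal | O=C/C=C(\C)C(OC)OC | intermediate
5 | 2-methylenepropane-1,3-diol | C=C(CO)CO | starting material
6 | 2-{[(4-methoxybenzyl)oxy]methyl}prop-2-en-1-ol | C=C(CO)COCc1ccc(OC)cc1 | intermediate
7 | 2-{[(4-methoxybenzyl)oxy]methyl}allyl methanesulfonate | C=C(COS(C)(=O)=O)COCc1ccc(OC)cc1 | intermediate (not isolated)
8 | tributyl(2-{[(4-methoxybenzyl)oxy]methyl}allyl)stannane | CCCC[Sn](CCCC)(CCCC)CC(=C)COCc1ccc(OC)cc1 | intermediate
9 | (2E,4S)-1,1-dimethoxy-6-{[(4-methoxybenzyl)oxy]methyl}-2-methylhepta-2,6-dien-4-ol | COC(OC)/C(C)=C/[C@@H](O)CC(=C)COCc1ccc(OC)cc1 | intermediate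
10 | acrylate of 9 | COC(OC)/C(C)=C/[C@@H](OC(=O)C=C)CC(=C)COCc1ccc(OC)cc1 | intermediate
11 | (6S)-6-[(1E)-3,3-dimethoxy-2-methylprop-1-enyl]-4-{[(4-methoxybenzyl)oxy]methyl}-5,6-dihydro-2H-pyran-2-one | COC(OC)/C(C)=C/[C@@H]1CC(COCc2ccc(OC)cc2)=CC(=O)O1 | intermediate
12 | lactol of 11 (anomeric mixture) | COC(OC)/C(C)=C/[C@@H]1CC(COCc2ccc(OC)cc2)=CC(O)O1 | intermediate
13 | (2E,4S,6E,8E)-9-iodo-1,1-dimethoxy-6-{[(4-methoxybenzyl)oxy]methyl}-2-methylnona-2,6,8-trien-4-ol | COC(OC)/C(C)=C/[C@@H](O)C/C(COCc1ccc(OC)cc1)=C\C=C\I | intermediate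
14 | (S)-citramalic acid, (2S)-2-hydroxy-2-methylbutanedioic acid | C[C@](O)(CC(=O)O)C(=O)O | starting material
15 | O-trifluoroacetyl citramalic anhydride | C[C@]1(OC(=O)C(F)(F)F)CC(=O)OC1=O | intermediate (not isolated)
16 | (3S)-3-hydroxy-4-methoxy-3-methyl-4-oxobutanoic acid | C[C@](O)(CC(=O)O)C(=O)OC | intermediate
17 | ester of the C3 hydroxyl of 13 with the free carboxyl of 16 | COC(OC)/C(C)=C/[C@@H](OC(=O)C[C@](C)(O)C(=O)OC)C/C(COCc1ccc(OC)cc1)=C\C=C\I | intermediate
18 | bis(trimethylsilyl) ketene acetal of 17 (C11 cis to OSi) | COC(OC)/C(C)=C/[C@@H](O/C(O[Si](C)(C)C)=C/[C@](C)(O[Si](C)(C)C)C(=O)OC)C/C(COCc1ccc(OC)cc1)=C\C=C\I | intermediate (not isolated)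
19 | Claisen acid: C9 acid; C10 bears C1 (Me, CH(OMe)2, (E)-C2=C3 chain to the dienyl iodide) and C11 (OH, Me, CO2Me) | OC(=O)[C@H]([C@](C)(C(OC)OC)/C=C/C/C(COCc1ccc(OC)cc1)=C\C=C\I)[C@](C)(O)C(=O)OC | intermediate
20 | isobutyl carbonic anhydride of 19 | CC(C)COC(=O)OC(=O)[C@H]([C@](C)(C(OC)OC)/C=C/C/C(COCc1ccc(OC)cc1)=C\C=C\I)[C@](C)(O)C(=O)OC | intermediate (not isolated)
21 | C9 primary alcohol (reduced 19) | OC[C@H]([C@](C)(C(OC)OC)/C=C/C/C(COCc1ccc(OC)cc1)=C\C=C\I)[C@](C)(O)C(=O)OC | intermediate
22 | C9 aldehyde | O=C[C@H]([C@](C)(C(OC)OC)/C=C/C/C(COCc1ccc(OC)cc1)=C\C=C\I)[C@](C)(O)C(=O)OC | intermediate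
23 | ten-membered (2E,5E,7E)-trien-9-ol with C1 (Me, CH(OMe)2), C5 CH2OPMB, C10 side chain C11 (OH, Me, CO2Me) | O[C@H]1/C=C/C=C(COCc2ccc(OC)cc2)\C/C=C/[C@@](C)(C(OC)OC)[C@@H]1[C@](C)(O)C(=O)OC | intermediate
24 | 7,8-epoxy-9-ol of 23 | O[C@H]1[C@H]2O[C@@H]2/C=C(COCc2ccc(OC)cc2)\C/C=C/[C@@](C)(C(OC)OC)[C@@H]1[C@](C)(O)C(=O)OC | intermediate
25 | 2-bromopropanoic acid (racemic) | CC(Br)C(=O)O | starting material
26 | 7-O-(2-bromopropanoyl)-8,9-diol | O[C@H]1[C@@H](O)[C@@H](OC(=O)C(C)Br)/C=C(COCc2ccc(OC)cc2)\C/C=C/[C@@](C)(C(OC)OC)[C@@H]1[C@](C)(O)C(=O)OC | intermediate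
27 | 8-ketone of 26 | O[C@H]1C(=O)[C@@H](OC(=O)C(C)Br)/C=C(COCc2ccc(OC)cc2)\C/C=C/[C@@](C)(C(OC)OC)[C@@H]1[C@](C)(O)C(=O)OC | intermediate
28 | γ-lactone 8,9,11-triol with (E)-C2=C3 | O[C@H]1[C@]2(O)[C@@H](C)C(=O)O[C@H]2/C=C(COCc2ccc(OC)cc2)\C/C=C/[C@@](C)(C(OC)OC)[C@@H]1[C@](C)(O)C(=O)OC | intermediate
29 | 2,3-epoxide of 28 | O[C@H]1[C@]2(O)[C@@H](C)C(=O)O[C@H]2/C=C(COCc2ccc(OC)cc2)\C[C@H]2O[C@@H]2[C@@](C)(C(OC)OC)[C@@H]1[C@](C)(O)C(=O)OC | intermediate
30 | 2,6-lutidinium N,O-acetal triflate of the tris(triethylsilyl) ether | CC[Si](CC)(CC)O[C@H]1[C@]2(O[Si](CC)(CC)CC)[C@@H](C)C(=O)O[C@H]2/C=C(COCc2ccc(OC)cc2)\C[C@H]2O[C@@H]2[C@@](C)(C(OC)[n+]2c(C)cccc2C)[C@@H]1[C@](C)(O[Si](CC)(CC)CC)C(=O)OC.[O-]S(=O)(=O)C(F)(F)F | intermediate (not isolated)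
31 | C14 aldehyde 8,9,11-tris(triethylsilyl) ether | CC[Si](CC)(CC)O[C@H]1[C@]2(O[Si](CC)(CC)CC)[C@@H](C)C(=O)O[C@H]2/C=C(COCc2ccc(OC)cc2)\C[C@H]2O[C@@H]2[C@@](C)(C=O)[C@@H]1[C@](C)(O[Si](CC)(CC)CC)C(=O)OC | intermediate
32 | lithium enolate of the α-silyl β-lactone on C14 (C14 epimers) | CC[Si](CC)(CC)O[C@H]1[C@]2(O[Si](CC)(CC)CC)[C@@H](C)C(=O)O[C@H]2/C=C(COCc2ccc(OC)cc2)\C[C@H]2O[C@@H]2[C@@](C)(C2OC(O[Li])=C2[Si](C)(C)C)[C@@H]1[C@](C)(O[Si](CC)(CC)CC)C(=O)OC | intermediate (not isolated)
33 | cyclohexanone with cis-fused β-lactone across C13–C14 | CC[Si](CC)(CC)O[C@@H]1[C@@H]2[C@](C)(C3OC(=O)C3C(=O)[C@@]2(C)O[Si](CC)(CC)CC)[C@H]2O[C@@H]2C/C(COCc2ccc(OC)cc2)=C\[C@@H]2OC(=O)[C@H](C)[C@]21O[Si](CC)(CC)CC | intermediate (not isolated)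
34 | cyclohexenone 8,9,11-tris(triethylsilyl) ether, C16 PMB ether | CC[Si](CC)(CC)O[C@@H]1[C@@H]2[C@](C)(C=CC(=O)[C@@]2(C)O[Si](CC)(CC)CC)[C@H]2O[C@@H]2C/C(COCc2ccc(OC)cc2)=C\[C@@H]2OC(=O)[C@H](C)[C@]21O[Si](CC)(CC)CC | intermediate
35 | cyclohexenone 8,9,11-triol, C16 PMB ether | O[C@@H]1[C@@H]2[C@](C)(C=CC(=O)[C@@]2(C)O)[C@H]2O[C@@H]2C/C(COCc2ccc(OC)cc2)=C\[C@@H]2OC(=O)[C@H](C)[C@]21O | intermediate
36 | 9,11-diacetate, C16 PMB ether | CC(=O)O[C@@H]1[C@@H]2[C@](C)(C=CC(=O)[C@@]2(C)OC(C)=O)[C@H]2O[C@@H]2C/C(COCc2ccc(OC)cc2)=C\[C@@H]2OC(=O)[C@H](C)[C@]21O | intermediate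
37 | CNP0155754.2 | CC(=O)O[C@@H]1[C@@H]2[C@](C)(C=CC(=O)[C@@]2(C)OC(C)=O)[C@H]2O[C@@H]2C/C(CO)=C\[C@@H]2OC(=O)[C@H](C)[C@]21O | target

**Step count and risks**
Total: 25 steps. Longest linear sequence: 22 steps (1, 2, 5–9, 11–25).

1. Step 22 (proposed new method). The β-lactone enolate may ring-open to the silyl acrylate before the Dieckmann closure onto the hindered ester, or the CO2 loss at the neopentyl C14 may be accompanied by a 1,2-shift. Fallback from 31: aldol addition of the lithium enolate of allyl acetate (LDA, THF, −78 °C) should give the β-hydroxy allyl ester F1. LiHMDS (−78 → 0 °C) should then close the six-membered ring by Dieckmann condensation onto the C12 methyl ester to give the β-keto allyl ester F2. Pd(PPh3)4/morpholine should remove the allyl group with loss of CO2 to give the β-hydroxy ketone F3. Mesylation and elimination (MsCl, Et3N; DBU) should then give 34, where the route is rejoined.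

2. Step 15. Intermolecular coupling or protodeiodination may outrun closure of the strained triene ring, and facial selectivity at C9 may be poor if the chromium chelate does not form. Fallback from 21: elimination of hydrogen iodide with NaHMDS (THF, −78 → 0 °C) should give the terminal enyne diol F4, and Dess–Martin oxidation the ynal F5. Hydroboration of the alkyne with dicyclohexylborane, boron-to-zinc exchange with Et2Zn and amino-alcohol-catalysed intramolecular addition of the alkenylzinc to the aldehyde should then give 23.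

3. Step 19. Reductive cleavage of the α-acyloxy or α-hydroxy ketone by SmI2 may compete with enolate formation, and the face of C8 attacked may be set by the ring conformation instead of by chelation. Fallback from 24: Ti(OiPr)4/benzoic acid opening should give the 7-benzoate diol F6, and Dess–Martin oxidation the 8-ketone F7. Chelation-controlled aldol addition of the lithium enolate of methyl propanoate (MgBr2·OEt2, THF, −78 °C) should give the β-hydroxy ester F8. K2CO3/MeOH should remove the benzoate, and the freed C7 alkoxide should lactonise to 28.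

**Further compounds**
F1 | step 22 | β-hydroxy allyl ester (aldol adduct at C14) | CC[Si](CC)(CC)O[C@H]1[C@]2(O[Si](CC)(CC)CC)[C@@H](C)C(=O)O[C@H]2/C=C(COCc2ccc(OC)cc2)\C[C@H]2O[C@@H]2[C@@](C)(C(O)CC(=O)OCC=C)[C@@H]1[C@](C)(O[Si](CC)(CC)CC)C(=O)OC
F2 | step 22 | cyclic β-keto allyl ester (C13 allyl carboxylate, C14 hydroxyl) | CC[Si](CC)(CC)O[C@@H]1[C@@H]2[C@](C)(C(O)C(C(=O)OCC=C)C(=O)[C@@]2(C)O[Si](CC)(CC)CC)[C@H]2O[C@@H]2C/C(COCc2ccc(OC)cc2)=C\[C@@H]2OC(=O)[C@H](C)[C@]21O[Si](CC)(CC)CC
F3 | step 22 | 14-hydroxy cyclohexanone | CC[Si](CC)(CC)O[C@@H]1[C@@H]2[C@](C)(C(O)CC(=O)[C@@]2(C)O[Si](CC)(CC)CC)[C@H]2O[C@@H]2C/C(COCc2ccc(OC)cc2)=C\[C@@H]2OC(=O)[C@H](C)[C@]21O[Si](CC)(CC)CC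
F4 | step 15 | terminal enyne diol | OC[C@H]([C@](C)(C(OC)OC)/C=C/C/C(COCc1ccc(OC)cc1)=C\C#C)[C@](C)(O)C(=O)OC
F5 | step 15 | ynal | O=C[C@H]([C@](C)(C(OC)OC)/C=C/C/C(COCc1ccc(OC)cc1)=C\C#C)[C@](C)(O)C(=O)OC
F6 | step 19 | 7-benzoate 8,9-diol | O[C@H]1[C@@H](O)[C@@H](OC(=O)c2ccccc2)/C=C(COCc2ccc(OC)cc2)\C/C=C/[C@@](C)(C(OC)OC)[C@@H]1[C@](C)(O)C(=O)OC
F7 | step 19 | 7-benzoate 8-ketone | O[C@H]1C(=O)[C@@H](OC(=O)c2ccccc2)/C=C(COCc2ccc(OC)cc2)\C/C=C/[C@@](C)(C(OC)OC)[C@@H]1[C@](C)(O)C(=O)OC
F8 | step 19 | C8 aldol adduct with methyl propanoate (7-benzoate) | O[C@H]1[C@](O)([C@@H](C)C(=O)OC)[C@@H](OC(=O)c2ccccc2)/C=C(COCc2ccc(OC)cc2)\C/C=C/[C@@](C)(C(OC)OC)[C@@H]1[C@](C)(O)C(=O)OC
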